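The data were computed from invented constants, and the scatter is random.

The slowness of the last of the substrate was what I had to price before choosing the next charge of partner B, since a flask can hold enough partner B and still not finish in time.

all flasks: substrate 20 mM
- blue: partner A 19 mM; partner B 11 mM (fed, over 80 s); protic impurity 4 mM; run made earlier
- grey: partner A 19 mM; partner B 150 mM (fed, over 80 s); protic impurity 4 mM; run made earlier
- winter: partner A 19.0 mM; partner B 12.0 mM (fed, over 80 s); protic impurity 4.00 mM; time 4.0 min
- spring: partner A 19.0 mM; partner B 40.0 mM (fed, over 80 s); protic impurity 4.00 mM; time 4.0 min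
- autumn: partner A 19.0 mM; partner B 100 mM (fed, over 80 s); protic impurity 4.00 mM; time 4.0 min
- midnight: partner A 19.0 mM; partner B 8.00 mM (fed, over 80 s); protic impurity 4.00 mM; time 4.0 min
- dusk: partner A 19.0 mM; partner B 26.0 mM (fed, over 80 s); protic impurity 4.00 mM; time 4.0 min

| run | time / min | open intermediate / % | product / % |
|---|---|---|---|
| blue | 0.250 | 2.1 | 0 |
| blue | 0.833 | 14.2 | 0 |
| blue | 1.33 | 27.4 | 0 |
| blue | 2.00 | 37.0 | 0.4 |
| blue | 3.00 | 40.9 | 1.1 |
| blue | 4.00 | 41.9 | 1.9 |
| grey | 0.250 | 23.8 | 0 |
| grey | 0.833 | 88.5 | 3.5 |
| grey | 1.33 | 89.0 | 11.3 |
| grey | 2.00 | 81.1 | 18.9 |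
| grey | 3.00 | 76.6 | 24.0 |
| grey | 4.00 | 75.2 | 24.6 |

(standard deviation of a reading: 0.3 percentage points)



1. the flasks put in order of amount of open intermediate, in percent of the substrate charged, best first, at 4.0 min (winter / spring / autumn / midnight / dusk)
2. the same order at 50 s (winter / spring / autumn / midnight / dusk)
3. the amount of open intermediate, in percent of the substrate charged of the flask you put first, at 4.0 min
4. the amount of open intermediate, in percent of the substrate charged of the flask you put last, at 4.0 min

From the blue run I took a share f, the part of the charged partner B found as open intermediate plus product at 4.00 min: f = 79.6%. Applied to midnight, f gave 31.9% of the substrate converted, so I put midnight last, with winter above it. Clearing the substrate needed a charge of 25.1 mM at that share.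

Speed came from the first grey reading. Taking partner B as fed, unconsumed, up to 0.250 min, I read a rate constant k of 1.29 L mol⁻¹ s⁻¹. I called S the surplus, the charge minus that need. Treating S as a steady excess against the last substrate, a pseudo-first-order picture, I reckoned a clearing half-life τ of ln(2) divided by kS; that steadiness was my assumption and not a reading.

Dusk has S of 0.886 mM, much less than its charge, a margin I judged too thin for τ to mean anything, so I did not count on dusk clearing. Spring has S of 14.9 mM, so τ is 0.602 min, shorter than the 160 s after the feed. That left 4.65% of the substrate by my reckoning. Surplus has a price, though: grey ended with 24.6% product against 1.9% in blue. So I chose spring over autumn and put it first; dusk against autumn I could not separate. At 50 s the feed was still running, so I ranked the flasks by charge.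

The forecast, which differed from my reckoning by putting dusk first, gave dusk > spring > autumn > winter > midnight at 4.0 min and autumn > spring > dusk > winter > midnight at 50 s, with 91% on top and 30% last, on the ground that “dusk just clears it”.

The flasks gave spring > dusk > autumn > winter > midnight at 4.0 min and autumn > spring > dusk > winter > midnight at 50 s, with spring at 87.1% and midnight at 30.8%. The steps were these:

    substrate + partner B → open intermediate (k = 1.50 L mol⁻¹ s⁻¹)
    partner B + partner A → second intermediate (k = 0.200 L mol⁻¹ s⁻¹)
    open intermediate + second intermediate ⇌ product (K = 25.0 L mol⁻¹, k = 0.770 L mol⁻¹ s⁻¹)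
    partner B + protic impurity → quenched reagent (k = 0.820 L mol⁻¹ s⁻¹)
    second intermediate → decomposed reagent (k = 2.80 × 10⁻⁴ s⁻¹)

Spring held 11.5% product at 4.00 min, and its substrate stood at 1.43% against my 4.65% from τ of 0.602 min. Dusk, with S of 0.886 mM, reached 80.0% open intermediate and still held 14.3% of its substrate at 4.00 min.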